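(All runs were computed for substances that don't exist, noise included.)

Of the 0.400 M of starting material charged to the eta run, 60.7% stands as product at 13 h. Of the 1.00 M charged to the zeta run, 37.6% does at the same time.

| setting | zeta | eta | delta | gamma |
|---|---|---|---|---|
| starting material | 1.00 M | 0.400 M | 1.00 M | 0.500 M |
| reagent | 2.00 M | 1.40 M | 2.00 M | 1.00 M |
| free catalyst | 0.0800 M | 0.0800 M | 0.0400 M | 0.0800 M |
| time |  |  |  | 13 h |

| run | time / h | [product] / M |
|---|---|---|
| zeta run | 1.6 | 0.053 |
| zeta run | 3.2 | 0.138 |
| zeta run | 4.9 | 0.220 |
| zeta run | 6.5 | 0.243 |
| zeta run | 8.1 | 0.297 |
| zeta run | 9.8 | 0.335 |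
| zeta run | 11 | 0.365 |
| zeta run | 13 | 0.376 |
| eta run | 1.6 | 0.047 |
| eta run | 3.2 | 0.073 |
| eta run | 4.9 | 0.134 |
| eta run | 6.5 | 0.172 |
| eta run | 8.1 | 0.199 |
| eta run | 9.8 | 0.236 |
| eta run | 11 | 0.212 |
| eta run | 13 | 0.243 |
| delta run | 1.6 | 0.023 |
| delta run | 3.2 | 0.067 |
| delta run | 4.9 | 0.125 |
| delta run | 6.5 | 0.137 |
| delta run | 8.1 | 0.166 |
| delta run | 9.8 | 0.183 |
| delta run | 11 | 0.203 |
| delta run | 13 | 0.251 |

(readings scatter by 0.01 M)

- Overall: starting material + reagent -> product, with free catalyst as catalyst.
- Constant volume, constant temperature.
- What is held in complexes is read along with the free species.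
- "The second partner" is reagent.
- An order is taken over about fifteen percent of the charge, up and down.

* apparent order in [free catalyst] of the starting rate, round the charge of the zeta run (the rate where two percent of its starting material have turned into product)
* product in the gamma run at 13 h, as a share of the starting material charged

The smaller charge in the eta run turned the larger share, and the 0.500 M of starting material in the gamma run lies between the two. Call the share exponent the power by which the share made at 13 h falls as the charge rises. But two charges changed between eta and zeta, so there are two ways to read it.

Laid on starting material, the exponent is 0.524. Going from eta to the 0.500 M of gamma, that gives a share of 54.1%.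

Laid on reagent, it is 1.35. Going from zeta to the 1.00 M of gamma, that gives 95.5%, which is 0.478 M of product.

The two ways part, and the amounts show which one cheats. Gamma holds half of the zeta charge of each partner with the same free catalyst. Yet the reagent way gives it more product than the 0.376 M of zeta. So the starting-material way stands, and the reckoning here commits to 54.1%. That figure may lean high, since gamma has less reagent than eta.

For the catalyst order, the delta and zeta readings at 6.5 h give 0.827. This is a later reading over a wider step than the one asked, and it carries their scatter.

The forecast gives 0.9 and 47%, expecting gamma to “track eta closely”. Its share is lower than the one reckoned here.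

The flask gives an order of 0.74 and a share of 52.1%.

    free catalyst + starting material → catalyst-substrate complex (3.672 M⁻¹ h⁻¹)
    catalyst-substrate complex + reagent → loaded catalyst (0.9288 M⁻¹ h⁻¹)
    loaded catalyst → product + free catalyst (1.667 h⁻¹)
    2 starting material → homo dimer (0.1908 M⁻¹ h⁻¹)

On gamma, the share exponent lands 2 percentage points high. On zeta, it scales the 3.74 h that eta needs for a quarter of its charge up to 6.04 h, against the simulated 6.23 h. In the gamma run, part of the starting material passes into homo dimer. With that step taken away, the gamma run gives 67.0% against 52.1%, a difference of 15 points.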